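Which of the flasks below, alike in charge and differing in temperature, ends with the most target?

the same everywhere: partner 0.285 M
- alpha: substrate 0.42 M; reagent 0.60 M; temperature 48 °C; run made earlier
- theta: substrate 0.66 M; reagent 0.60 M; temperature 97 °C; run made earlier
- south-east: substrate 0.30 M; reagent 0.600 M; temperature 25 °C; time 3.0 h
- north-west: substrate 0.30 M; reagent 0.600 M; temperature 55 °C; time 3.0 h
- west: substrate 0.30 M; reagent 0.600 M; temperature 115 °C; time 3.0 h
- south: substrate 0.30 M; reagent 0.600 M; temperature 85 °C; time 3.0 h

- the flask with the highest amount of target, in percent of the substrate charged ("all alike" if they lie within 1.5 percentage points) (south-east / north-west / west / south / all alike)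
- final target, as a percentage of the substrate charged, in south-east
- final target, as a percentage of the substrate charged, in north-west
- final target, as a percentage of the substrate charged, in west
- final target, as a percentage of the substrate charged, in south

- the numbers in the tables scatter with a standard deviation of 1 percentage point
- a reading or a percentage of target counts all its forms, free or not

I have two earlier runs to go on.

| run | time / min | target / % |
|---|---|---|
| alpha | 10.0 | 14.6 |
| alpha | 20.0 | 18.3 |
| alpha | 30.0 | 21.0 |
| alpha | 40.0 | 19.6 |
| alpha | 50.0 | 22.3 |
| alpha | 60.0 | 21.1 |
| theta | 0.333 | 6.4 |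
| theta | 1.00 | 11.3 |
| theta | 1.50 | 12.4 |
| theta | 2.50 | 10.3 |
| theta | 4.00 | 10.4 |
| theta | 5.00 | 12.3 |

(readings scatter by 1 percentage point)

Reading down the target column, each run climbs and then wanders within the scatter, so I replace the flat part of each curve by its mean. Alpha gives 21.0% from 30.0 min on, with an error near 0.5 percentage points. Theta gives 11.3% from 1.00 min on, with an error near 0.45 points.

Setting one column against the other, theta stops lower although it is hotter and holds more substrate. Both runs charged 0.60 M of reagent, so I have no pair of runs that differ in reagent. I therefore keep a plain balance in which each target costs one substrate and one partner. In alpha, target divided by the product of the substrate and partner that this balance leaves is 1.35 L mol⁻¹. I call this the plateau quotient, an apparent equilibrium constant. In theta it is 0.609 L mol⁻¹.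

I let its logarithm fall evenly with temperature. That gives 1.96 L mol⁻¹ in south-east, 1.21 L mol⁻¹ in north-west, 0.740 L mol⁻¹ in south and 0.454 L mol⁻¹ in west. Solving the balance for the charge gives, in the same order, 28.2%, 21.1%, 15.1% and 10.3%, so I reckon south-east highest.

The first reading of each run, taken as an exponential rise, gives a time constant of 8.42 min in alpha and 0.401 min in theta. On the same even scale south-east has 35.1 min, which is shorter than its 3.0 h, so I expect that flask on its plateau.

The forecast, which says “Both runs level off well below full conversion”, names south-east with 27%, 21%, 15% and 11% for south-east, north-west, south and west, a little under mine in south-east and a little over mine in west.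

The flasks give south-east as highest, with 26.0% there, 21.4% in north-west, 16.3% in south and 11.6% in west.

    open intermediate + second intermediate → target (k = 0.00290 L mol⁻¹ s⁻¹, Ea = 53.0 kJ mol⁻¹)
    2 second intermediate → homo product (k = 0.00360 L mol⁻¹ s⁻¹, Ea = 65.0 kJ mol⁻¹)
    reagent + target → over-reaction product (k = 9.00 × 10⁻⁴ L mol⁻¹ s⁻¹, Ea = 58.0 kJ mol⁻¹)
    substrate + reagent → open intermediate (k = 0.00180 L mol⁻¹ s⁻¹, Ea = 51.0 kJ mol⁻¹)
    crystals ⇌ target, rate k5*(cs5 - [target]) while solid is left; crystals form when [target] > cs5 (solubility = 0.140 M, k = 0.120 s⁻¹)
    reagent + partner → second intermediate (k = 0.00100 L mol⁻¹ s⁻¹, Ea = 62.0 kJ mol⁻¹)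
    (constants at 25 °C)

West shows what the quotient is worth. I reckoned 10.3% and the flask holds 11.6%, yet reagent, the limiting reagent, stands at 0% and open intermediate at 59.8%. The substrate and partner actually left in west give a quotient of 134 L mol⁻¹, not 0.454 L mol⁻¹. For a neighbour of west charged with 0.71 M of partner, I reckon 22.6% from the same quotient, and that flask ends with 18.9% of target, reagent at 0% and substrate at 52.5%.

(The earlier runs and the new flask stem from a simulated flask with constants of no real substance; noise was put on by code.)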